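The vessel holds substrate and protic impurity, and partner runs in steadily over 6.0 min.

| flask | substrate | partner | protic impurity | remark | time |
|---|---|---|---|---|---|
| south | 0.040 M | 0.040 M (fed, over 6.0 min) | 0.012 M | run made earlier |  |
| north-west | 0.040 M | 0.090 M (fed, over 6.0 min) | 0.012 M | run made earlier |  |
| east | 0.060 M | 0.060 M (fed, over 6.0 min) | 0.012 M | run made earlier |  |
| flask | 0.040 M | 0.0600 M (fed, over 6.0 min) | 0.0120 M |  | 3.0 h |

- south (time / h: target / %, substrate / %): 0.0833: 6, 93; 0.167: 15, 80; 0.333: 17, 76; 0.500: 18, 76; 1.00: 11, 78; 2.00: 13, 85; 4.00: 12, 86
- north-west (time / h: target / %, substrate / %): 0.0833: 12, 87; 0.167: 25, 68; 0.333: 26, 65; 0.500: 24, 65; 1.00: 21, 75; 2.00: 15, 80; 4.00: 12, 85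
- east (time / h: target / %, substrate / %): 0.0833: 8, 88; 0.200: 18, 76; 0.500: 21, 75; 1.33: 14, 81; 4.00: 9, 88

(standard deviation of a reading: 1.5 percentage points)

- steps that have been proposed: substrate + partner <-> target + by-product; partner + protic impurity -> quenched reagent; 2 partner -> self-condensation product; target <-> isomer of the product

* time up to 3.0 h at which target stands highest
* the amount of target, in percent of the substrate charged, at that time

The east run looks nearly like the flask: it has the same partner and impurity charges but more substrate. In the east run, target reads 21% at 0.500 h and 9% at 4.00 h, while substrate comes back to 88%. I read that as an exchange running backward.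

So I carry one quantity. The flask has 1.20 spare equivalents, meaning partner charge less impurity charge, divided by substrate charge. The east run has 0.800, and the north-west run has 1.95.

The flask should stand above the east run because each substrate has more spare partner. It should stay below the north-west run, which has more still. Their peak readings differ by 4.3 percentage points per spare equivalent. My line therefore gives 22.7% for the flask, near the sample times 0.333 h to 0.500 h.

The forecast says 22% at 0.33 h, a little under mine. Its ground is this: “East has the same net partner but more substrate”.

    substrate + partner ⇌ target + by-product (K = 0.450, k = 0.0230 M⁻¹ s⁻¹)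
    partner + protic impurity → quenched reagent (k = 0.0500 M⁻¹ s⁻¹)
    2 partner → self-condensation product (k = 0.0360 M⁻¹ s⁻¹)
    target ⇌ isomer of the product (K = 0.340, k = 0.0180 s⁻¹)

The flask gives 22.0% at 0.334 h, against 22.7% on my line. Counted both ways together, the exchange step by itself relaxes with a half-life of 0.138 h at 3.00 h, shorter than the time allowed. At that end the flask holds 12.2% target and 83.6% substrate, with 3.09% of its partner left. With substrate cut to 0.016 M, the spare equivalents rise to 3.00, and my line gives 30.6%. That neighbour flask peaks at 27.8%.

Readings and results were computed for an exercise, and the scatter is random.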